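## Structural features

Jezonodione is a bicyclo[3.2.1]oct-3-ene-2,8-dione. With the atoms labelled C1 (enone carbonyl), C2 (enone CH), C3 (alkene carbon bearing the E-styryl group), C4 (bridgehead), C5 (bridging carbonyl), C6 (bridgehead between the two carbonyls), C7 (catechol-bearing CH) and C8 (resorcinol-bearing CH), it consists of cyclohexenone ring A (C1 to C6) and cyclopentanone ring B (C4–C5–C6–C7–C8), which share C4, C5 and C6. Four contiguous stereocentres lie on ring B (C4 R, C6 S, C7 R, C8 R in this numbering): the two aryl groups are trans, the C7 catechol is endo (cis to C1, under the C1–C3 bridge), the C8 resorcinol is exo (trans to C3), and the bridgeheads are cis by necessity. The fragile parts are the 1,3-dione whose central carbon C6 is a bridgehead (it cannot enolise, so nucleophiles open it by retro-Claisen cleavage), the push–pull dienone conjugated to a 4-oxygenated styrene (sensitive to acids and Lewis acids), and six phenols, two of them catechols that oxidise easily. The phenols are therefore masked until the last step and must come off mildly. Benzyl ethers (BCl3 with pentamethylbenzene at −78 °C) are chosen instead of methyl ethers, whose six-fold cleavage would expose the dione and the nucleophilic rings to BBr3 for hours. The real difficulty is ring B: a trans-3,4-diarylcyclopentanone whose α-carbons C4 and C6 differ only in which aryl group is two bonds away, yet C4 must carry C3 and C6 must carry C1. The key step exploits exactly this: ring B is made by expansion of a cyclobutanol in which benzylic C8 shifts onto C4, so the C5 ketone forms between a C4 that already carries C3 with its styryl group and a free C6 methylene.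

## Logic of the disconnections

22 ⇒ 21. The six phenolic O–H groups are traced back to O–benzyl bonds. Free catechols would not survive the oxidant of step 11, the electrophiles of steps 3 and 9 or the organometallics of steps 4, 5 and 8. The gain is that every earlier intermediate is a neutral ether. The demand is a cleavage that spares the bridgehead 1,3-dione and the dienone, hence benzyl and not methyl.

21 ⇒ 20. No skeletal bond is cut; the C1 carbonyl is taken back to a secondary allylic alcohol. A 1,3-dione with a bridgehead between the carbonyls has no enolate to drive a Claisen-type closure, so C1 must arrive at the aldehyde level and be oxidised afterwards. The forward step needs a neutral oxidant, because the C1 carbinol ionises easily.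

20 ⇒ 19. The C1–C6 bond is cut (aldol retron, C1 carbinol β to the C5 ketone). This opens ring A, leaves a monocyclic cyclopentanone, removes the C6 stereocentre and makes the C1 configuration irrelevant. The forward step demands that the C6 enamine attacks and that the aldehyde sits cis to C4 on the C2=C3 bond; the tether then fixes C6.

19 ⇒ 17. The C1–C2 bond is cut, removing the formyl carbon from the diene terminus. What remains is a 2-substituted 1-aryl-1,3-diene whose CH2 end is its most nucleophilic carbon. The forward step demands a formylation that chooses this carbon over the oxygenated rings.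

17 ⇒ 14 + 16. Two bonds are cut, C4–C8 and C3–C(styryl), and C8 is reconnected to C5, which contracts ring B to a cyclobutanol bearing an allene (C4=C3=C2). Here the C4/C6 problem disappears: the carbinol carbon C5 of 14 carries the future C4 as a substituent, so the regiochemistry of ring B is decided by which ring bond migrates, and the styryl unit arrives in the same operation. The forward step demands attack of the alkenylpalladium species at the central allene carbon and migration of benzylic C8, not C6, with retention at C8.

14 ⇒ 13 ⇒ 10 + 11. The allene is traced to a propargylic methyl ether (forward: hydride onto C4, methoxide lost from C2), and the C5–C4 bond is cut to a cyclobutanone and an acetylide. The gain is a ketone holding only the two aryl-bearing stereocentres. The forward steps demand a non-basic acetylide, because the α-aryl proton at C8 is acidic, and hydride delivery to the alkyne carbon next to the carbinol.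

10 ⇒ 5 + 7. Both C5–C8 and C6–C7 are cut ([2+2] retron): C5–C6 becomes a keteniminium and C7–C8 an E-alkene. This is the largest simplification of the route, since both aryl-bearing stereocentres go back to a flat stilbene. The forward step demands regiochemistry (C5 to the carbon bearing the 3,5-dioxygenated ring), trans geometry and absolute configuration, the last supplied by the C2-symmetric amine.

5 ⇒ 1 + 2 + 3 (through 4). The C7=C8 double bond is cut by an olefination retron, giving catalogue benzyl ethers. The forward step demands E selectivity, which a benzylic phosphonate carbanion provides.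

16 ⇒ 15 ⇒ 3. The C–Br bond is traced to a carboxyl group and the acrylic acid to the aldehyde already used for 5. Both forward steps must give the E geometry.

7 ⇒ 6. The N–acyl bond is cut; 6 is bought as a single enantiomer and is released again in step 3.

## Other disconnections considered

Alternative 1: The cut is the C2=C3 bond of ring A. Forward, cyclopentanone A1 (ethynyl on C4 and allyl on C6, on the same face of ring B) would be treated with second-generation Grubbs catalyst under ethylene. Ring-closing enyne metathesis would join C2 to C3, close ring A and leave a vinyl group on C3, giving A2. By the usual locants A2 is a 2-ethenylbicyclo[3.2.1]oct-2-en-8-one, since the vinyl group sits on the alkene carbon next to the bridgehead.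
- In its favour: the closure is irreversible, neutral and needs no enolisation. On the ring A closure itself it is the better plan, because the chosen route relies on an aldol equilibrium in step 10.
- Against it here: A2 lacks the C1 oxygen and the aryl group of the styryl unit, so a late allylic oxidation at C1 (beside two benzylic methines and electron-rich rings) and a Heck arylation or cross-metathesis would still be needed. A1 needs the C6 allyl group cis to the C7 aryl group, the less stable arrangement at an epimerisable centre, and contains an α-ethynyl ketone that isomerises readily to the allenyl ketone. A1 also presupposes different substituents on C4 and C6, the regiochemical problem the chosen ring expansion solves.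
- Comparison: in structure both plans close ring A last from a ring B ketone and are equal in how C7 and C8 would be set. In mechanism the metathesis is kinetically cleaner than the aldol, whereas the chosen plan brings C1 in at the right oxidation level and fixes C6 by the tether. In step economy the alternative would be longer by the oxidation, the arylation and the extra steps to A1.

Alternative 2: The cut is the C5–C6 bond of ring B. Forward, pent-4-enal A3 would be treated with [Rh(BINAP)]BF4, a cationic complex of monovalent rhodium. A3 has the C5 aldehyde on C4, which already bears a 3-silyloxypropyl chain, the C8 stereocentre, and a 1,1-disubstituted C6=C7 alkene carrying the 3,4-dimethoxyphenyl group. The aldehyde C–H bond adds to rhodium, the acyl hydride adds across the alkene and reductive elimination forms C5–C6, closing ring B as A4 and creating C7.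
- In its favour: enantiocontrol is catalytic, which is better than the stoichiometric (if recoverable) auxiliary of the chosen plan, and the step is redox-neutral and atom-economical. The C4/C6 regiochemistry is unambiguous because C4 carries its chain before the ring exists; on that point it equals the chosen plan.
- Against it here: A3 already holds the C4 and C8 stereocentres, which need their own asymmetric construction in an open chain and may be mismatched with the catalyst. Decarbonylation competes. A4 carries only a saturated three-carbon chain, so the styryl group on C3, the C2=C3 bond, the C1 oxidation and the C1–C6 closure would all remain.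
- Comparison: in structure A4 corresponds to 17 without the diene, so the chosen key step delivers more of the target in one operation. In mechanism both rest on well-known metal catalysis; the hydroacylation creates a stereocentre under catalyst control, the ring expansion only relays stereocentres. In step economy the alternative would be clearly longer after its key step.

Alternative 3: The cut is the C1–C6 bond of ring A. Forward, keto-dienal A5 would be treated with a secondary amine and an acid. The C6 enamine of the cyclopentanone adds to the C1 aldehyde of the dienal chain on C4, closing ring A as allylic alcohol A6 (either C1 epimer).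
- In its favour: C1 arrives at the oxidation level needed for the dione, C6 is set by the tether and the conditions are nearly neutral. It is the same transformation as step 10 of the chosen plan (19 to 20 in the benzyl series), so on this bond the two plans are equal.
- Against it as the strategy-bearing step: it is reversible, C4 is labile in A5, and it leaves open how ring B, with its stereocentres and with C3 on the correct α-carbon, is made.
- Comparison: in structure the alternative addresses ring A and the chosen key step ring B, so they complement each other more than they compete. In mechanism the aldol is the gentler but less certain event. In step economy there is no difference, since the chosen route contains this closure. The ring expansion is ranked as the key step because it removes the one problem no later step could repair.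

Key step: step 8

Assumption: the (2R,5R)-amine is taken to give the (2S,3S)-cyclobutanone in step 3; if a first run shows the opposite sense of induction, the (2S,5S)-amine is used and nothing else changes.

## Route

Step 1
Reactants: 1 3,5-bis(benzyloxy)benzyl bromide; 2 triethyl phosphite; 3 3,4-bis(benzyloxy)benzaldehyde
Product: 5 (E)-1,2-bis(benzyloxy)-4-{2-[3,5-bis(benzyloxy)phenyl]ethenyl}benzene, via benzylphosphonate 4 (not isolated)
Conditions: P(OEt)3, neat, 140 °C; volatiles removed; then 3, KOtBu, THF, 0 °C → rt
Reagents that add atoms: none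
Why: Michaelis–Arbuzov reaction of the benzylic bromide gives phosphonate 4, whose potassium carbanion adds to the aldehyde in a Horner–Wadsworth–Emmons olefination. Reversible adduct formation from this semi-stabilised carbanion funnels to the E-alkene, and benzyl ethers are inert to both stages.

Step 2
Reactants: 6 (2R,5R)-2,5-dimethylpyrrolidine
Product: 7 1-[(2R,5R)-2,5-dimethylpyrrolidin-1-yl]ethan-1-one
Conditions: Ac2O, Et3N, CH2Cl2, 0 °C → rt
Reagents that add atoms: acetic anhydride CC(=O)OC(C)=O
Why: Plain N-acylation of the secondary amine. The C2-symmetric amide is the precursor of a keteniminium whose two faces are equivalent, so only one mode of alkene approach exists.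

Step 3
Reactants: 7 1-[(2R,5R)-2,5-dimethylpyrrolidin-1-yl]ethan-1-one; 5 (E)-1,2-bis(benzyloxy)-4-{2-[3,5-bis(benzyloxy)phenyl]ethenyl}benzene
Product: 10 (2S,3S)-3-[3,4-bis(benzyloxy)phenyl]-2-[3,5-bis(benzyloxy)phenyl]cyclobutan-1-one, via keteniminium triflate 8 (not isolated), via cyclobutaniminium triflate 9 (not isolated)
Conditions: Tf2O, 2,4,6-collidine, ClCH2CH2Cl, −25 °C → 80 °C; then H2O, NaHCO3, 60 °C
Reagents that add atoms: water O
Why: Tf2O activates the amide oxygen and collidine removes an α-proton to give keteniminium 8, which adds to the stilbene in a stepwise polar [2+2] cycloaddition: its central carbon (C5) bonds to the alkene carbon bearing the 3,5-dioxygenated ring (C8) so that the cation develops next to the para-oxygenated ring (C7), collapse onto C6 gives 9, and hydrolysis gives 10 and frees the auxiliary. The trans relation follows from the E-alkene and is also the stable one at the epimerisable C8. The two methyl groups of the C2-symmetric amine leave one approach of the alkene to the C=N bond open, which sets C7 and C8 together; 10 should crystallise, so its enantiomeric purity can be raised by recrystallisation.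

Step 4
Reactants: 11 3-methoxyprop-1-yne; 10 (2S,3S)-3-[3,4-bis(benzyloxy)phenyl]-2-[3,5-bis(benzyloxy)phenyl]cyclobutan-1-one
Product: 13 (1S,2S,3S)-3-[3,4-bis(benzyloxy)phenyl]-2-[3,5-bis(benzyloxy)phenyl]-1-(3-methoxyprop-1-yn-1-yl)cyclobutan-1-ol, via lithium acetylide 12 (not isolated)
Conditions: n-BuLi, THF, −78 °C; CeCl3, −78 °C; then 10, −78 → −40 °C
Reagents that add atoms: none
Why: 1,2-Addition of the weakly basic organocerium acetylide to the strained ketone, so that the acidic α-aryl proton at C8 is not removed; attack anti to the neighbouring C8 aryl group should give mainly the (1S)-carbinol. The carbinol configuration is of no consequence, because this carbon becomes the C5 carbonyl in step 8.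

Step 5
Reactants: 13 (1S,2S,3S)-3-[3,4-bis(benzyloxy)phenyl]-2-[3,5-bis(benzyloxy)phenyl]-1-(3-methoxyprop-1-yn-1-yl)cyclobutan-1-ol
Product: 14 (1R,2S,3S)-3-[3,4-bis(benzyloxy)phenyl]-2-[3,5-bis(benzyloxy)phenyl]-1-(propa-1,2-dien-1-yl)cyclobutan-1-ol
Conditions: LiAlH4, THF, 0 → 60 °C
Reagents that add atoms: none
Why: Hydroxyl-directed trans-hydroalumination puts hydride on the alkyne carbon next to the carbinol (C4) and aluminium on C3; anti elimination of methoxide from this vinylalanate (overall an SN2′ hydride substitution) gives the terminal allene. No stereocentre is touched and aryl benzyl ethers are inert to the hydride.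

Step 6
Reactants: 3 3,4-bis(benzyloxy)benzaldehyde
Product: 15 (E)-3-[3,4-bis(benzyloxy)phenyl]prop-2-enoic acid
Conditions: malonic acid, pyridine, piperidine (cat.), 90 °C
Reagents that add atoms: malonic acid OC(=O)CC(=O)O
Why: Knoevenagel–Doebner condensation with decarboxylation, which gives the E-cinnamic acid.

Step 7
Reactants: 15 (E)-3-[3,4-bis(benzyloxy)phenyl]prop-2-enoic acid
Product: 16 (E)-1,2-bis(benzyloxy)-4-(2-bromoethenyl)benzene
Conditions: NBS, LiOAc (cat.), MeCN–H2O, rt
Reagents that add atoms: N-bromosuccinimide O=C1CCC(=O)N1Br
Why: Catalytic Hunsdiecker-type bromodecarboxylation: bromonium attack at the α-carbon of the electron-rich cinnamate, assisted by the para oxygen, then loss of CO2 gives the E-alkenyl bromide. One equivalent of NBS and the acrylate-deactivated ring should keep nuclear bromination down.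

Step 8
Reactants: 14 (1R,2S,3S)-3-[3,4-bis(benzyloxy)phenyl]-2-[3,5-bis(benzyloxy)phenyl]-1-(propa-1,2-dien-1-yl)cyclobutan-1-ol; 16 (E)-1,2-bis(benzyloxy)-4-(2-bromoethenyl)benzene
Product: 17 (2R,3R,4S)-4-[3,4-bis(benzyloxy)phenyl]-3-[3,5-bis(benzyloxy)phenyl]-2-{(3E)-4-[3,4-bis(benzyloxy)phenyl]buta-1,3-dien-2-yl}cyclopentan-1-one
Conditions: Pd(PPh3)4 (5 mol %), Ag2CO3, toluene, 80 °C
Reagents that add atoms: none
Why: Zerovalent palladium inserts into the C–Br bond of 16 with retention of the E geometry, and the resulting alkenylpalladium bromide (divalent palladium), made more electrophilic by Ag2CO3, adds across the allene of 14 so that the styryl group bonds to the central carbon C3 and a π-allyl complex over C4–C3–C2 results. The strained ring bond C5–C8, lying anti to palladium, then shifts from C5 to the allyl terminus C4 while the C5 alkoxide becomes the carbonyl (a semipinacol 1,2-shift), which forms C4–C8 and returns zerovalent palladium. The closest known reaction type is the zerovalent-palladium-catalysed arylative or alkenylative ring expansion of 1-allenylcyclobutanols to 2-(1-substituted vinyl)cyclopentanones. Ring B is closed by ring enlargement, four- to five-membered, through this 1,2-carbon shift onto an exocyclic carbon and not by an end-to-end cyclisation; relief of cyclobutane strain and formation of the C=O bond drive it. The new stereocentre C4 is set first by attack on the allyl face opposite palladium and then by thermodynamic control, because it is α to the ketone and allylic: it should settle trans to the C8 aryl group, giving the all-trans (2R,3R,4S) ketone. The step needs migration of C8 and not of the C6 methylene; C8 is secondary and benzylic, the better migrating carbon in semipinacol shifts, and its bond to C5 is the weaker one. The shift is suprafacial with retention at C8, so C7 and C8 keep the configuration set in step 3 (the descriptor at C8 changes from S to R only because the priorities change). A weak, insoluble base in toluene is chosen so that the diene of 17 does not drift into conjugation with the ketone, and either carbinol epimer of 14 can be used because C5 becomes trigonal.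

Step 9
Reactants: 17 (2R,3R,4S)-4-[3,4-bis(benzyloxy)phenyl]-3-[3,5-bis(benzyloxy)phenyl]-2-{(3E)-4-[3,4-bis(benzyloxy)phenyl]buta-1,3-dien-2-yl}cyclopentan-1-one
Product: 19 (2Z,4E)-5-[3,4-bis(benzyloxy)phenyl]-3-{(1R,2R,3S)-3-[3,4-bis(benzyloxy)phenyl]-2-[3,5-bis(benzyloxy)phenyl]-5-oxocyclopentyl}penta-2,4-dienal, via dienyliminium chloride 18 (not isolated)
Conditions: POCl3, DMF, CH2Cl2, 0 °C → rt; then aq NaOAc
Reagents that add atoms: N,N-dimethylformamide CN(C)C=O (carbon C1); water O (aldehyde oxygen)
Why: Vilsmeier–Haack formylation of a diene: the chloroiminium ion attacks the terminal CH2 (C2) because this gives a tertiary allylic cation at C3 that is delocalised onto the para-benzyloxystyryl unit; loss of a proton gives conjugated iminium 18 and hydrolysis the dienal. The resorcinol ring, flanked by a secondary alkyl group and two benzyloxy groups, is the main competitor and is more hindered and less nucleophilic than the diene terminus. Attack through the C4 dienol tautomer would lead to the same product, and the C2=C3 geometry and C4 equilibrate through the vinylogous enol (C4 resting trans to the C8 aryl group).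

Step 10
Reactants: 19 (2Z,4E)-5-[3,4-bis(benzyloxy)phenyl]-3-{(1R,2R,3S)-3-[3,4-bis(benzyloxy)phenyl]-2-[3,5-bis(benzyloxy)phenyl]-5-oxocyclopentyl}penta-2,4-dienal
Product: 20 C1 carbinol of jezonodione hexabenzyl ether (bicyclo[3.2.1]octenone with OH on C1, C2=C3, E-styryl on C3, C5 ketone; C4 R, C6 S, C7 R, C8 R; both C1 epimers)
Conditions: pyrrolidine (0.3 equiv), AcOH (0.3 equiv), wet THF, rt
Reagents that add atoms: none
Why: Intramolecular enamine aldol reaction (6-enolexo): the pyrrolidine enamine on the C6 side of the ketone adds to the C1 aldehyde and hydrolysis of the iminium returns the β-hydroxy ketone, which cannot dehydrate because C6 is a bridgehead. C6 is set by the tether, since the new bond must be cis to the C4–C3 bond; the C2=C3 geometry and the labile C4 centre of 19 interconvert under the conditions, and the major isomer, with the C3 arm trans to the C8 aryl group, is expected to close. Both C1 epimers are carried on.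

Step 11
Reactants: 20 C1 carbinol of jezonodione hexabenzyl ether (both C1 epimers)
Product: 21 (1S,5R,6R,7R)-7-[3,4-bis(benzyloxy)phenyl]-6-[3,5-bis(benzyloxy)phenyl]-4-{(E)-2-[3,4-bis(benzyloxy)phenyl]ethenyl}bicyclo[3.2.1]oct-3-ene-2,8-dione
Conditions: Dess–Martin periodinane, NaHCO3, CH2Cl2, 0 °C → rt
Reagents that add atoms: none
Why: Dess–Martin oxidation of the secondary allylic alcohol under bicarbonate buffer, which avoids acid at the easily ionised C1 carbinol. Making the 1,3-dione by oxidation avoids any Claisen-type equilibrium, which a dione with a bridgehead central carbon would lose; the C1 epimers converge and no stereocentre is affected.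

Step 12
Reactants: 21 (1S,5R,6R,7R)-7-[3,4-bis(benzyloxy)phenyl]-6-[3,5-bis(benzyloxy)phenyl]-4-{(E)-2-[3,4-bis(benzyloxy)phenyl]ethenyl}bicyclo[3.2.1]oct-3-ene-2,8-dione
Product: 22 jezonodione, (1S,5R,6R,7R)-7-(3,4-dihydroxyphenyl)-6-(3,5-dihydroxyphenyl)-4-[(E)-2-(3,4-dihydroxyphenyl)ethenyl]bicyclo[3.2.1]oct-3-ene-2,8-dione
Conditions: BCl3, pentamethylbenzene, CH2Cl2, −78 °C; then MeOH–CHCl3, −78 °C
Reagents that add atoms: none
Why: BCl3 cleaves aryl benzyl ethers at −78 °C and pentamethylbenzene captures the benzyl cations, which would otherwise alkylate the freed resorcinol and catechol rings. Alkenes, ketones and the enone should not be attacked at this temperature, and no base or nucleophile that could open the 1,3-dione is present.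

## Compound list

1 | 3,5-bis(benzyloxy)benzyl bromide | BrCc1cc(OCc2ccccc2)cc(OCc2ccccc2)c1 | starting material
2 | triethyl phosphite | CCOP(OCC)OCC | starting material
3 | 3,4-bis(benzyloxy)benzaldehyde | O=Cc1ccc(OCc2ccccc2)c(OCc2ccccc2)c1 | starting material
4 | diethyl [3,5-bis(benzyloxy)benzyl]phosphonate | CCOP(=O)(Cc1cc(OCc2ccccc2)cc(OCc2ccccc2)c1)OCC | intermediate
5 | (E)-1,2-bis(benzyloxy)-4-{2-[3,5-bis(benzyloxy)phenyl]ethenyl}benzene | c1(/C=C/c2ccc(OCc3ccccc3)c(OCc3ccccc3)c2)cc(OCc2ccccc2)cc(OCc2ccccc2)c1 | intermediate
6 | (2R,5R)-2,5-dimethylpyrrolidine | C[C@@H]1CC[C@@H](C)N1 | starting material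
7 | 1-[(2R,5R)-2,5-dimethylpyrrolidin-1-yl]ethan-1-one | C[C@@H]1CC[C@@H](C)N1C(C)=O | intermediate
8 | (2R,5R)-1-ethenylidene-2,5-dimethylpyrrolidinium triflate (keteniminium salt) | C[C@@H]1CC[C@@H](C)[N+]1=C=C.[O-]S(=O)(=O)C(F)(F)F | intermediate
9 | (2R,5R)-1-{(2S,3S)-3-[3,4-bis(benzyloxy)phenyl]-2-[3,5-bis(benzyloxy)phenyl]cyclobutylidene}-2,5-dimethylpyrrolidinium triflate | C[C@@H]1CC[C@@H](C)[N+]1=C1C[C@H](c2ccc(OCc3ccccc3)c(OCc3ccccc3)c2)[C@H]1c1cc(OCc2ccccc2)cc(OCc2ccccc2)c1.[O-]S(=O)(=O)C(F)(F)F | intermediate
10 | (2S,3S)-3-[3,4-bis(benzyloxy)phenyl]-2-[3,5-bis(benzyloxy)phenyl]cyclobutan-1-one (aryl groups trans) | O=C1C[C@H](c2ccc(OCc3ccccc3)c(OCc3ccccc3)c2)[C@H]1c1cc(OCc2ccccc2)cc(OCc2ccccc2)c1 | intermediate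
11 | 3-methoxyprop-1-yne | C#CCOC | starting material
12 | lithium 3-methoxyprop-1-yn-1-ide | [Li]C#CCOC | intermediate
13 | (1S,2S,3S)-3-[3,4-bis(benzyloxy)phenyl]-2-[3,5-bis(benzyloxy)phenyl]-1-(3-methoxyprop-1-yn-1-yl)cyclobutan-1-ol (OH cis to the C2 aryl group) | O[C@@]1(C#CCOC)C[C@H](c2ccc(OCc3ccccc3)c(OCc3ccccc3)c2)[C@H]1c1cc(OCc2ccccc2)cc(OCc2ccccc2)c1 | intermediate
14 | (1R,2S,3S)-3-[3,4-bis(benzyloxy)phenyl]-2-[3,5-bis(benzyloxy)phenyl]-1-(propa-1,2-dien-1-yl)cyclobutan-1-ol | O[C@@]1(C=C=C)C[C@H](c2ccc(OCc3ccccc3)c(OCc3ccccc3)c2)[C@H]1c1cc(OCc2ccccc2)cc(OCc2ccccc2)c1 | intermediate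
15 | (E)-3-[3,4-bis(benzyloxy)phenyl]prop-2-enoic acid | OC(=O)/C=C/c1ccc(OCc2ccccc2)c(OCc2ccccc2)c1 | intermediate
16 | (E)-1,2-bis(benzyloxy)-4-(2-bromoethenyl)benzene | Br/C=C/c1ccc(OCc2ccccc2)c(OCc2ccccc2)c1 | intermediate
17 | (2R,3R,4S)-4-[3,4-bis(benzyloxy)phenyl]-3-[3,5-bis(benzyloxy)phenyl]-2-{(3E)-4-[3,4-bis(benzyloxy)phenyl]buta-1,3-dien-2-yl}cyclopentan-1-one (all-trans) | C=C(/C=C/c1ccc(OCc2ccccc2)c(OCc2ccccc2)c1)[C@@H]1C(=O)C[C@H](c2ccc(OCc3ccccc3)c(OCc3ccccc3)c2)[C@H]1c1cc(OCc2ccccc2)cc(OCc2ccccc2)c1 | intermediate
18 | N,N-dimethyliminium chloride of dienal 19 (C1=N+Me2) | C[N+](C)=C/C=C(/C=C/c1ccc(OCc2ccccc2)c(OCc2ccccc2)c1)[C@@H]1C(=O)C[C@H](c2ccc(OCc3ccccc3)c(OCc3ccccc3)c2)[C@H]1c1cc(OCc2ccccc2)cc(OCc2ccccc2)c1.[Cl-] | intermediate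
19 | (2Z,4E)-5-[3,4-bis(benzyloxy)phenyl]-3-{(1R,2R,3S)-3-[3,4-bis(benzyloxy)phenyl]-2-[3,5-bis(benzyloxy)phenyl]-5-oxocyclopentyl}penta-2,4-dienal | O=C/C=C(/C=C/c1ccc(OCc2ccccc2)c(OCc2ccccc2)c1)[C@@H]1C(=O)C[C@H](c2ccc(OCc3ccccc3)c(OCc3ccccc3)c2)[C@H]1c1cc(OCc2ccccc2)cc(OCc2ccccc2)c1 | intermediate
20 | C1 carbinol of jezonodione hexabenzyl ether (C4 R, C6 S, C7 R, C8 R; C1 epimers, C1 left undefined) | OC1C=C(/C=C/c2ccc(OCc3ccccc3)c(OCc3ccccc3)c2)[C@@H]2C(=O)[C@H]1[C@H](c1ccc(OCc3ccccc3)c(OCc3ccccc3)c1)[C@H]2c1cc(OCc2ccccc2)cc(OCc2ccccc2)c1 | intermediate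
21 | jezonodione hexabenzyl ether, (1S,5R,6R,7R)-7-[3,4-bis(benzyloxy)phenyl]-6-[3,5-bis(benzyloxy)phenyl]-4-{(E)-2-[3,4-bis(benzyloxy)phenyl]ethenyl}bicyclo[3.2.1]oct-3-ene-2,8-dione | O=C1C=C(/C=C/c2ccc(OCc3ccccc3)c(OCc3ccccc3)c2)[C@@H]2C(=O)[C@H]1[C@H](c1ccc(OCc3ccccc3)c(OCc3ccccc3)c1)[C@H]2c1cc(OCc2ccccc2)cc(OCc2ccccc2)c1 | intermediate
22 | jezonodione, (1S,5R,6R,7R)-7-(3,4-dihydroxyphenyl)-6-(3,5-dihydroxyphenyl)-4-[(E)-2-(3,4-dihydroxyphenyl)ethenyl]bicyclo[3.2.1]oct-3-ene-2,8-dione | O=C1C=C(/C=C/c2ccc(O)c(O)c2)[C@@H]2C(=O)[C@H]1[C@H](c1ccc(O)c(O)c1)[C@H]2c1cc(O)cc(O)c1 | target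

## Step count and least certain steps

Total steps: 12. Longest linear sequence: 9 (steps 1, 3, 4, 5, 8, 9, 10, 11, 12); steps 2, 6 and 7 are side branches.

Key step (step 8). The most likely failures are migration of the C6 methylene in place of benzylic C8, opening of the cyclobutanol by β-carbon elimination from the palladium alkoxide before the allene is engaged, and base-induced drift of the diene into conjugation with the new ketone. The fallback separates ring expansion from C–C coupling. From 14, a bromonium-induced semipinacol rearrangement (NBS, CH2Cl2, −78 °C, where ring bromination should be slow relative to the hydroxyl-assisted shift) would give (2S,3R,4S)-2-(1-bromoethenyl)-3,4-diarylcyclopentanone F1; its stronger cationic character at C4 favours the benzylic migrating carbon even more. From 16, Miyaura borylation (B2pin2, PdCl2(dppf), KOPh, toluene) would give the (E)-styrylboronic acid pinacol ester F2. Suzuki–Miyaura coupling of the two (PdCl2(dppf), K3PO4, THF–H2O, 40 °C) comes back to the route at 17.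

Formylation (step 9). The most likely failure is loss of chemoselectivity: formylation of the resorcinol ring, or chloroformylation through the C6 enol of the ketone. The fallback uses the acidity of C4–H instead of the nucleophilicity of the free diene. From 17, TBSOTf and Et3N (CH2Cl2, 0 °C) should give the conjugated silyl dienol ether F3. A vinylogous Mukaiyama reaction with trimethyl orthoformate (BF3·OEt2, CH2Cl2, −78 °C) at the terminal carbon C2 would give the enone dimethyl acetal F4. Mild acid hydrolysis (PPTS, wet acetone), with tautomerisation, comes back to the route at 19.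

Aldol closure (step 10). The most likely failures are an unfavourable equilibrium (retro-aldol back to the stabilised dienal), sequestration of the amine as a vinylogous enaminone through C4, Mannich-type capture of the enal iminium, and erosion of diastereoselectivity by closure through the minor C4 epimer. The fallback closes the same bond at the acid oxidation level, where it is irreversible. From 19, Pinnick oxidation (NaClO2, NaH2PO4, 2-methyl-2-butene, t-BuOH–H2O) would give the (2Z,4E)-dienoic acid F5. Acid-promoted intramolecular C-acylation of the ketone through the mixed anhydride (TFAA, then BF3·OEt2, CH2Cl2, 0 °C) comes back to the route at 21, by-passing 20 and step 11.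

Keteniminium cycloaddition (step 3). The most likely failures are electrophilic attack of the keteniminium on the resorcinol ring in place of the alkene, and poor facial selectivity. The fallback changes both the two-carbon partner and the source of chirality. From 5, dichloroketene cycloaddition (Cl3CCOCl, Zn–Cu, Et2O), which has the same polarity and therefore the same regiochemistry, would give the racemic trans-2,2-dichlorocyclobutanone F6. Dechlorination (Zn, AcOH) gives racemic 10, which is resolved by chromatography on a chiral stationary phase and comes back to the route at 10.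

Allene formation (step 5). The most likely failures are reduction stopping at the allylic ether without elimination, and opening of the strained cyclobutanol alkoxide on heating. The fallback builds the allene by one-carbon homologation. From 10, HC≡CMgBr (THF, −78 °C) would give the (1S,2S,3S)-1-ethynylcyclobutanol F7, and a Crabbé homologation ((CH2O)n, CuI, Cy2NH, dioxane, reflux) comes back to the route at 14.

## Further compounds

F1 | step 8 | (2S,3R,4S)-4-[3,4-bis(benzyloxy)phenyl]-3-[3,5-bis(benzyloxy)phenyl]-2-(1-bromoethenyl)cyclopentan-1-one | C=C(Br)[C@@H]1C(=O)C[C@H](c2ccc(OCc3ccccc3)c(OCc3ccccc3)c2)[C@H]1c1cc(OCc2ccccc2)cc(OCc2ccccc2)c1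
F2 | step 8 | (E)-2-{2-[3,4-bis(benzyloxy)phenyl]ethenyl}-4,4,5,5-tetramethyl-1,3,2-dioxaborolane | CC1(C)OB(/C=C/c2ccc(OCc3ccccc3)c(OCc3ccccc3)c2)OC1(C)C
F3 | step 9 | tert-butyldimethylsilyl dienol ether of 17 (C4=C5 enol, O-silyl on C5) | C=C(/C=C/c1ccc(OCc2ccccc2)c(OCc2ccccc2)c1)C1=C(O[Si](C)(C)C(C)(C)C)C[C@H](c2ccc(OCc3ccccc3)c(OCc3ccccc3)c2)[C@H]1c1cc(OCc2ccccc2)cc(OCc2ccccc2)c1
F4 | step 9 | enone dimethyl acetal (C3=C4 alkene conjugated to the C5 ketone, CH2CH(OMe)2 on C3, alkene geometry undefined) | COC(OC)CC(/C=C/c1ccc(OCc2ccccc2)c(OCc2ccccc2)c1)=C1C(=O)C[C@H](c2ccc(OCc3ccccc3)c(OCc3ccccc3)c2)[C@H]1c1cc(OCc2ccccc2)cc(OCc2ccccc2)c1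
F5 | step 10 | (2Z,4E)-5-[3,4-bis(benzyloxy)phenyl]-3-{(1R,2R,3S)-3-[3,4-bis(benzyloxy)phenyl]-2-[3,5-bis(benzyloxy)phenyl]-5-oxocyclopentyl}penta-2,4-dienoic acid | OC(=O)/C=C(/C=C/c1ccc(OCc2ccccc2)c(OCc2ccccc2)c1)[C@@H]1C(=O)C[C@H](c2ccc(OCc3ccccc3)c(OCc3ccccc3)c2)[C@H]1c1cc(OCc2ccccc2)cc(OCc2ccccc2)c1
F6 | step 3 | trans-3-[3,4-bis(benzyloxy)phenyl]-4-[3,5-bis(benzyloxy)phenyl]-2,2-dichlorocyclobutan-1-one (racemic, one enantiomer drawn) | O=C1C(Cl)(Cl)[C@H](c2ccc(OCc3ccccc3)c(OCc3ccccc3)c2)[C@H]1c1cc(OCc2ccccc2)cc(OCc2ccccc2)c1
F7 | step 5 | (1S,2S,3S)-3-[3,4-bis(benzyloxy)phenyl]-2-[3,5-bis(benzyloxy)phenyl]-1-ethynylcyclobutan-1-ol | O[C@@]1(C#C)C[C@H](c2ccc(OCc3ccccc3)c(OCc3ccccc3)c2)[C@H]1c1cc(OCc2ccccc2)cc(OCc2ccccc2)c1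
A1 | alternative 1 | 2-allyl-3-(3,4-dimethoxyphenyl)-4-(3,5-dimethoxyphenyl)-5-ethynylcyclopentan-1-one (allyl and ethynyl cis) | C#C[C@@H]1C(=O)[C@H](CC=C)[C@H](c2ccc(OC)c(OC)c2)[C@H]1c1cc(OC)cc(OC)c1
A2 | alternative 1 | 6-(3,4-dimethoxyphenyl)-7-(3,5-dimethoxyphenyl)-2-ethenylbicyclo[3.2.1]oct-2-en-8-one | C1C=C(C=C)[C@@H]2C(=O)[C@H]1[C@H](c1ccc(OC)c(OC)c1)[C@H]2c1cc(OC)cc(OC)c1
A3 | alternative 2 | 5-(tert-butyldimethylsilyloxy)-2-[2-(3,4-dimethoxyphenyl)-1-(3,5-dimethoxyphenyl)prop-2-en-1-yl]pentanal | O=C[C@@H](CCCO[Si](C)(C)C(C)(C)C)[C@H](c1cc(OC)cc(OC)c1)C(=C)c1ccc(OC)c(OC)c1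
A4 | alternative 2 | 2-[3-(tert-butyldimethylsilyloxy)propyl]-4-(3,4-dimethoxyphenyl)-3-(3,5-dimethoxyphenyl)cyclopentan-1-one | O=C1[C@@H](CCCO[Si](C)(C)C(C)(C)C)[C@H](c2cc(OC)cc(OC)c2)[C@@H](c2ccc(OC)c(OC)c2)C1
A5 | alternative 3 | (2Z,4E)-5-(3,4-dimethoxyphenyl)-3-[3-(3,4-dimethoxyphenyl)-2-(3,5-dimethoxyphenyl)-5-oxocyclopentyl]penta-2,4-dienal | O=C/C=C(/C=C/c1ccc(OC)c(OC)c1)[C@@H]1C(=O)C[C@H](c2ccc(OC)c(OC)c2)[C@H]1c1cc(OC)cc(OC)c1
A6 | alternative 3 | C1 carbinol of jezonodione hexamethyl ether (either C1 epimer) | OC1C=C(/C=C/c2ccc(OC)c(OC)c2)[C@@H]2C(=O)[C@H]1[C@H](c1ccc(OC)c(OC)c1)[C@H]2c1cc(OC)cc(OC)c1
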